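**Count the partner.** Read the recipes and earlier runs below, and ask what each plateau is worth.

| setting | alder | elm | birch | noon | spring | summer | autumn |
|---|---|---|---|---|---|---|---|
| left-handed substrate | 0.013 M | 0.013 M | 0.013 M | 0.013 M | 0.013 M | 0.013 M | 0.013 M |
| right-handed substrate | 0.013 M | 0.013 M | 0.013 M | 0.013 M | 0.013 M | 0.013 M | 0.013 M |
| partner | 0.022 M | 0.034 M | 0.0156 M | 0.0156 M | 0.0156 M | 0.0156 M | 0.0156 M |
| free catalyst | 1.9 mM | 1.9 mM | 0.95 mM | 1.9 mM | 1.9 mM | 1.9 mM | 1.9 mM |
| impurity | 0.22 mM | 0.22 mM | 0.22 mM | 0.22 mM | 0.22 mM | 0.22 mM | 0.22 mM |
| temperature | 75 °C | 100 °C | 75 °C | 120 °C |  | 100 °C | 80 °C |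
| remark | run made earlier | run made earlier | run made earlier |  | at 80 °C until 3.0 min, from then on at 120 °C |  |  |
| time |  |  |  | 6.0 min | 6.0 min | 6.0 min | 6.0 min |

- alder (time / min: left-handed product / %): 2.50: 45.5; 6.00: 44.0; 15.0: 42.2; 40.0: 42.4
- elm (time / min: left-handed product / %): 0.667: 49.2; 2.00: 50.2; 4.00: 50.3; 10.0: 50.3
- birch (time / min: left-handed product / %): 8.00: 31.2; 20.0: 30.4; 25.0: 29.8; 40.0: 30.0

(readings scatter by 0.3 percentage points)

- free catalyst is single-handed; left-handed substrate and right-handed substrate are mirror images of each other, charged as a racemate, each of them at the stated concentration
- candidate steps: partner + free catalyst + left-handed substrate -> free catalyst + left-handed product; partner + free catalyst + right-handed substrate -> free catalyst + right-handed product; partner + free catalyst -> spent catalyst A; free catalyst + impurity -> spent catalyst B; left-handed product <-> right-handed product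

1. the flask that comes out highest in amount of left-handed product, in percent of the left-handed substrate and right-handed substrate together charged, or "all alike" when all lie within 1.5 percentage points (noon / spring / summer / autumn / all alike)
2. left-handed product at the end, in percent of the left-handed substrate and right-handed substrate together charged, noon
3. left-handed product at the end, in percent of the left-handed substrate and right-handed substrate together charged, spring
4. left-handed product at the end, in percent of the left-handed substrate and right-handed substrate together charged, summer
5. left-handed product at the end, in percent of the left-handed substrate and right-handed substrate together charged, autumn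

**The even split.** Each coupling step spends one partner and makes one product, so partner is the limiting reagent wherever less of it is charged than of the substrates together. The products are mirror images of equal energy, so their interconversion tends to an even split, and that split is the zero of your scale. Call the racemic ceiling half of the smaller of partner and substrates together, in percent of the substrates charged: 30.0% for the new flasks. The same reckoning gives alder 42.3%, and alder's last reading is 42.4%. It gives birch 30.0%, and birch's last reading is 30.0%. Elm, with more partner than substrates, gets 50.0% and reads 50.3%.

**The excess.** Alder's left-handed product stands 3.2 percentage points above its ceiling at 2.50 min, but 1.7 points above it at 6.00 min. Read as a first-order decay, that is 0.181 /min. Kinetic control is giving way to thermodynamic control.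

**My reckoning.** Autumn is the coolest new flask, yet warmer than alder. As a rough guess, I allow its decay a factor of 1.41. I do not carry alder's excess over to autumn, since alder holds more partner. Birch holds the same partner charge as autumn, so I start instead from birch's first reading, 1.2 points above its ceiling at 8.00 min. Birch has half the free catalyst, so this transfer is only an estimate. With that factor, autumn's 6.0 min count as 8.49 min on birch's clock, so I estimate that autumn keeps about 1.1 points, which is less than the margin of 1.5 points. I expect autumn near 31.1% and the hotter flasks near 30.0%, so I would call them alike.

**The forecast.** The forecast differs from me on the choice: it names autumn. It gives noon 28.8%, spring 29.9%, summer 29.8% and autumn 31%, on the ground that “partner limits conversion, and the product racemises”.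

**The result.**

    partner + free catalyst + left-handed substrate → free catalyst + left-handed product (k = 33000 /M²/s, Ea = 15.0 kJ/mol)
    partner + free catalyst + right-handed substrate → free catalyst + right-handed product (k = 15000 /M²/s, Ea = 20.0 kJ/mol)
    partner + free catalyst → spent catalyst A (k = 0.800 /M/s, Ea = 47.0 kJ/mol)
    free catalyst + impurity → spent catalyst B (k = 3800 /M/s, Ea = 26.0 kJ/mol)
    left-handed product ⇌ right-handed product (k = 0.0190 /s, Ea = 101 kJ/mol)
    (constants at 100 °C)

Noon gives 29.9%, spring 30.0%, summer 29.9% and autumn 30.9%, so the answer is all alike. Autumn stands 0.90 points above the ceiling of 30.0%. The forecast's gap from noon to autumn was 2.2 points, but the flasks show 1.00 point, inside the margin. Now charge spring's neighbour with 0.027 M of partner, more than the 0.0260 M of substrates together. The ceiling moves to 50.0%, and that neighbour gives 50.0% of right-handed product and 50.0% of left-handed product.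

(All runs are calculated for substances that don't exist; scatter was added.)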